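Readings and results stem from a simulated flask from invented constants, noise included.

A ratio reads these flasks: h, the right-handed substrate lost in the first seconds per free catalyst charged. A single-handed catalyst meets a racemate here, beside a solid reagent and a protic impurity.

| flask | left-handed substrate | right-handed substrate | protic impurity | solid reagent | free catalyst | remark | time |
|---|---|---|---|---|---|---|---|
| gamma | 0.25 M | 0.25 M | 0.50 M | 0.30 M | 85 mM | run made earlier |  |
| beta | 0.38 M | 0.38 M | 0.50 M | 0.30 M | 85 mM | run made earlier |  |
| zeta | 0.50 M | 0.50 M | 0.25 M | 0.30 M | 85 mM | run made earlier |  |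
| flask | 0.50 M | 0.50 M | 0.500 M | 0.300 M | 85 mM |  | 2.5 min |

| run | time / s | left-handed substrate / % | right-handed substrate / % |
|---|---|---|---|
| gamma | 10.0 | 48.6 | 37.9 |
| gamma | 12.0 | 48.5 | 37.5 |
| gamma | 15.0 | 49.0 | 36.9 |
| gamma | 25.0 | 48.8 | 35.1 |
| gamma | 40.0 | 49.3 | 34.7 |
| gamma | 60.0 | 48.8 | 33.4 |
| gamma | 90.0 | 49.5 | 32.2 |
| beta | 12.0 | 49.6 | 40.4 |
| beta | 25.0 | 49.6 | 39.4 |
| beta | 40.0 | 50.1 | 38.2 |
| beta | 50.0 | 49.5 | 37.6 |
| beta | 60.0 | 49.5 | 37.7 |
| beta | 80.0 | 48.9 | 37.7 |
| beta | 90.0 | 49.2 | 37.0 |
| zeta | 10.0 | 49.4 | 42.8 |
| zeta | 15.0 | 49.5 | 42.1 |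
| zeta | 25.0 | 49.4 | 41.5 |
| zeta | 50.0 | 49.8 | 40.9 |
| zeta | 90.0 | 49.4 | 39.7 |

(scatter of a reading: 0.3 percentage points)

- free catalyst is single-handed; left-handed substrate and right-handed substrate are mirror images of each other, charged as a racemate, each of them at the stated concentration
- solid reagent is a solid; its amount is given per volume of the solution
- at the start none of the solid reagent is in solution
- an excess is below zero if the other one leads

- part of the left-handed substrate and right-handed substrate charged together that has reacted at 2.5 min
- excess of left-handed product over right-handed product in the product at 2.5 min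
- excess of right-handed substrate over left-handed substrate among what is left of the two at 2.5 min

From 15.0 s to 90.0 s the right-handed substrate of the zeta run drifts down at 3.20 × 10⁻⁴ M s⁻¹. The beta run, with twice the impurity and less substrate, drifts at 3.31 × 10⁻⁴ M s⁻¹.

Turn the question round: if the missing substrate were product, the drift would have to account for the zeta loss at 10.0 s. It accounts for 0.320 % of the charge, far less than the 7.20 % lost. Carried back to the start, the drift leaves a burst of 0.0742 M in the zeta run, less than the 85 mM of catalyst charged, so the burst is read as substrate sitting on the catalyst, and h, the share of the catalyst so loaded, reads 87.3 % there.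

With h carried over and the drift of the zeta run assumed to hold on to 2.5 min, this reckoning gives the flask 7.42 % of the charge held and 4.80 % as right-handed product. At 90.0 s the left-handed substrate of the zeta run reads 0.600 % below its charge, twice the scatter. Counted whole as product in the flask, that gives a rough excess of left-handed over right-handed product of −77.8 %.

The forecast, which differs on that excess, says 11.7 % reacted, a product excess of −90 % and a substrate excess of −11.9 %, reasoning “so the right-handed product leads”.

The flask gives 12.9 % reacted, a product excess of −80.9 % and a substrate excess of −13.0 %.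

    free catalyst + left-handed substrate ⇌ catalyst intermediate A (K = 1.20 L mol⁻¹, k = 32.0 L mol⁻¹ s⁻¹)
    free catalyst + right-handed substrate ⇌ catalyst intermediate B (K = 48.0 L mol⁻¹, k = 1.00 L mol⁻¹ s⁻¹)
    partner + catalyst intermediate A → free catalyst + left-handed product (k = 0.140 L mol⁻¹ s⁻¹)
    partner + catalyst intermediate B → free catalyst + right-handed product (k = 0.0540 L mol⁻¹ s⁻¹)
    partner + protic impurity → quenched reagent (k = 0.0190 L mol⁻¹ s⁻¹)
    solid reagent ⇌ partner, rate k6*(cs6 - [partner]) while solid is left; crystals form when [partner] > cs6 (solubility = 0.0840 M, k = 0.230 s⁻¹)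
    2 free catalyst ⇌ resting dimer (K = 2200 L mol⁻¹, k = 0.170 L mol⁻¹ s⁻¹)

At 2.50 min catalyst intermediate B, the resting state of the flask, holds 87.6 % of the catalyst charged. At that time the flask holds right-handed product at 4.67 % and left-handed product at 0.493 % of the substrates charged. The neighbouring flask, the same but with 0.14 M of free catalyst, gets from h a held amount of 12.2 % of the substrates charged, and at 2.50 min its catalyst intermediate B stands at 11.7 % of them.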